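**Retrosynthetic overview**
- The hexasubstituted hydroquinone ring is formed last and in one operation, by annulating a four-carbon sulfonyl butenolide onto a chiral cyclohexenone that already carries both stereocentres.
- Key bond C4a–C5: the sulfone-stabilised butenolide C5 anion (a masked acyl anion) attacks the enone β-carbon; Dieckmann closure (C8a–C8) and loss of sulfinate then give the 5,8-diol with OMe and iPr already in place.
- The enone comes from a 6,6-disubstituted cyclohex-2-enone by Wharton 1,3-carbonyl transposition.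
- Its quaternary centre comes from a Michael addition to methyl acrylate anti to the isopropenyl group; the isopropenyl centre comes from a copper-catalysed asymmetric conjugate addition to 2-methylcyclohex-2-enone.
- Ring order: the carbocycle (ring B) is carried through from the commercial cyclohexenone; the aromatic ring (ring C) is built in the final step.

Assumption: positions are named by tetralone numbering (C1 ketone, C3 CH–isopropenyl, C4 quaternary carbon, C5-OH, C6-OMe, C7-iPr, C8-OH; target = 3S,4S), and in step 1 the ligand enantiomer used is the one found by a test run to give the 3R adduct.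

**Route**

Step 1
Reactants: 1 2-methylcyclohex-2-en-1-one; 2 isopropenylmagnesium bromide
Product: 4 (2S,3R)-2-methyl-3-(prop-1-en-2-yl)cyclohexan-1-one, via bromomagnesium enolate 3 (not isolated)
Conditions: CuBr·SMe2 (5 mol %), 1-[2-(diphenylphosphino)ferrocenyl]ethyldicyclohexylphosphine (6 mol %, using the Josiphos enantiomer that gives 4), t-BuOMe, −78 °C; then 1 M HCl, 0 °C
Reagents that add atoms: none
Why: Copper-catalysed enantioselective conjugate addition of a Grignard reagent; the chiral monovalent copper–alkenyl complex delivers isopropenyl to one face of the β-carbon and sets C3 (R), while C2 is protonated to the trans isomer and is re-made in step 2, so its configuration does not matter.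

Step 2
Reactants: 4 (2S,3R)-2-methyl-3-(prop-1-en-2-yl)cyclohexan-1-one; 5 methyl acrylate
Product: 7 3-[(1S,6S)-1-methyl-2-oxo-6-(prop-1-en-2-yl)cyclohexyl]propanoic acid, via methyl ester 6 (not isolated)
Conditions: NaOMe (0.2 equiv), MeOH, 0 °C → rt; then 2 M NaOH (aq), rt; then HCl to pH 2
Reagents that add atoms: sodium hydroxide, [Na+].[OH-]
Why: Base-catalysed Michael addition through the more substituted (thermodynamic) enolate; allylic 1,2-strain puts the isopropenyl group axial and acrylate enters from the opposite face, so the new quaternary centre has the chain trans and the methyl cis to isopropenyl (the outcome known from Robinson annulations of 2,3-dialkylcyclohexanones); the ester is saponified in the same pot so that no ester is present in steps 5 and 10.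

Step 3
Reactants: 7 3-[(1S,6S)-1-methyl-2-oxo-6-(prop-1-en-2-yl)cyclohexyl]propanoic acid
Product: 8 3-[(1S,6S)-1-methyl-2-oxo-6-(prop-1-en-2-yl)cyclohex-3-en-1-yl]propanoic acid
Conditions: IBX (1.6 equiv), DMSO, 70 °C
Reagents that add atoms: none
Why: IBX dehydrogenation of a ketone to the enone; only one α-carbon carries hydrogens (the other is quaternary), so the position of the double bond is fixed and no stereocentre is touched.

Step 4
Reactants: 8 3-[(1S,6S)-1-methyl-2-oxo-6-(prop-1-en-2-yl)cyclohex-3-en-1-yl]propanoic acid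
Product: 9 3-[(1R,3S,4S,6R)-3-methyl-2-oxo-4-(prop-1-en-2-yl)-7-oxabicyclo[4.1.0]heptan-3-yl]propanoic acid
Conditions: 30% H2O2, NaOH (aq), MeOH, 0 °C → rt; then HCl to pH 3
Reagents that add atoms: hydrogen peroxide, OO
Why: Weitz–Scheffer nucleophilic epoxidation, which touches only the electron-poor enone and not the isopropenyl group; hydroperoxide adds to the β-carbon anti to the isopropenyl group as in carvone (major epoxide drawn), and either epoxide leads to the same enone 12 because the carbinol centre is oxidised in step 6.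

Step 5
Reactants: 9 3-[(1R,3S,4S,6R)-3-methyl-2-oxo-4-(prop-1-en-2-yl)-7-oxabicyclo[4.1.0]heptan-3-yl]propanoic acid
Product: 11 3-[(1R,4R,6S)-4-hydroxy-1-methyl-6-(prop-1-en-2-yl)cyclohex-2-en-1-yl]propanoic acid, via epoxy hydrazone 10 (not isolated)
Conditions: N2H4·H2O (3 equiv), AcOH (3 equiv), MeOH, 0 °C → rt
Reagents that add atoms: none
Why: Wharton transposition; the epoxy hydrazone fragments with loss of N2 to the allylic alcohol, which moves the oxygen to the former β-carbon and the alkene next to the quaternary carbon, with the C–O configuration of the epoxide retained.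

Step 6
Reactants: 11 3-[(1R,4R,6S)-4-hydroxy-1-methyl-6-(prop-1-en-2-yl)cyclohex-2-en-1-yl]propanoic acid
Product: 12 3-[(1R,6S)-1-methyl-4-oxo-6-(prop-1-en-2-yl)cyclohex-2-en-1-yl]propanoic acid
Conditions: Dess–Martin periodinane (1.3 equiv), CH2Cl2, 0 °C → rt
Reagents that add atoms: none
Why: Dess–Martin oxidation of a secondary allylic alcohol to the enone; the quaternary γ-carbon has no hydrogen, so the enone cannot deconjugate and the two stereocentres are untouched.

Step 7
Reactants: 13 ethyl 2-acetyl-3-methylbutanoate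
Product: 16 4-hydroxy-3-(propan-2-yl)furan-2(5H)-one, via 2-bromo ester 14 (not isolated), via 4-bromo ester 15 (not isolated)
Conditions: Br2 (1.0 equiv), CHCl3, 0 °C → rt, 16 h (HBr kept in); then neat, 130 °C
Reagents that add atoms: none
Why: Classical tetronic acid synthesis; α-bromination, HBr-mediated migration of bromine to the γ-carbon, then thermal lactonisation of the γ-bromo-β-keto ester with loss of bromoethane.

Step 8
Reactants: 16 4-hydroxy-3-(propan-2-yl)furan-2(5H)-one
Product: 17 4-methoxy-3-(propan-2-yl)furan-2(5H)-one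
Conditions: Me2SO4, K2CO3, acetone, reflux
Reagents that add atoms: dimethyl sulfate, COS(=O)(=O)OC
Why: O-alkylation of a vinylogous acid; C3 is fully substituted, so the tetronate anion is methylated on the C4 oxygen to give the vinylogous ester.

Step 9
Reactants: 17 4-methoxy-3-(propan-2-yl)furan-2(5H)-one
Product: 18 4-methoxy-5-(phenylsulfonyl)-3-(propan-2-yl)furan-2(5H)-one (racemic)
Conditions: LDA (2.1 equiv), THF, −78 °C; PhSO2F, −78 → −20 °C; then 1 M HCl
Reagents that add atoms: benzenesulfonyl fluoride, O=S(=O)(F)c1ccccc1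
Why: γ-Deprotonation of the methyl tetronate at C5 and sulfonylation of the dienolate with a sulfonyl fluoride; the second equivalent of base takes up the more acidic proton of the product.

Step 10
Reactants: 12 3-[(1R,6S)-1-methyl-4-oxo-6-(prop-1-en-2-yl)cyclohex-2-en-1-yl]propanoic acid; 18 4-methoxy-5-(phenylsulfonyl)-3-(propan-2-yl)furan-2(5H)-one
Product: 19 3-[(1S,2S)-5,8-dihydroxy-7-methoxy-1-methyl-4-oxo-6-(propan-2-yl)-2-(prop-1-en-2-yl)-1,2,3,4-tetrahydronaphthalen-1-yl]propanoic acid (the target)
Conditions: LiOtBu (4.2 equiv), THF/DMPU, −78 °C → rt, argon; then degassed 1 M HCl, Na2S2O4 wash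
Reagents that add atoms: none
Why: Proposed new method: the C5 anion of 18 is a sulfone-stabilised acyl anion equivalent and adds to the enone β-carbon of the lithium carboxylate of 12; the resulting enolate attacks the lactone carbonyl (Dieckmann), the opened α-sulfonyl alkoxide expels benzenesulfinate, and the ene-dione tautomerises to the hydroquinone, so the regiochemistry (C8-OH beside the ketone and iPr, C5-OH beside OMe and the quaternary carbon) follows from the mechanism and the two existing stereocentres are not involved; the closest known reaction is the Hauser–Kraus annulation of 3-(phenylsulfonyl)phthalides with cyclohexenones, here extended to a non-benzo-fused tetronate donor and a γ,γ-disubstituted enone.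

**Compound list**
1 | 2-methylcyclohex-2-en-1-one | CC1=CCCCC1=O | starting material
2 | isopropenylmagnesium bromide (prop-1-en-2-ylmagnesium bromide) | C=C(C)[Mg]Br | starting material
3 | bromo{[(3S)-2-methyl-3-(prop-1-en-2-yl)cyclohex-1-en-1-yl]oxy}magnesium | C=C(C)[C@@H]1CCCC(O[Mg]Br)=C1C | intermediate
4 | (2S,3R)-2-methyl-3-(prop-1-en-2-yl)cyclohexan-1-one | C=C(C)[C@@H]1CCCC(=O)[C@H]1C | intermediate
5 | methyl acrylate | C=CC(=O)OC | starting material
6 | methyl 3-[(1S,6S)-1-methyl-2-oxo-6-(prop-1-en-2-yl)cyclohexyl]propanoate | C=C(C)[C@@H]1CCCC(=O)[C@@]1(C)CCC(=O)OC | intermediate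
7 | 3-[(1S,6S)-1-methyl-2-oxo-6-(prop-1-en-2-yl)cyclohexyl]propanoic acid | C=C(C)[C@@H]1CCCC(=O)[C@@]1(C)CCC(=O)O | intermediate
8 | 3-[(1S,6S)-1-methyl-2-oxo-6-(prop-1-en-2-yl)cyclohex-3-en-1-yl]propanoic acid | C=C(C)[C@@H]1CC=CC(=O)[C@@]1(C)CCC(=O)O | intermediate
9 | 3-[(1R,3S,4S,6R)-3-methyl-2-oxo-4-(prop-1-en-2-yl)-7-oxabicyclo[4.1.0]heptan-3-yl]propanoic acid | C=C(C)[C@@H]1C[C@H]2O[C@H]2C(=O)[C@@]1(C)CCC(=O)O | intermediate
10 | 3-[(1S,3S,4S,6R)-2-hydrazinylidene-3-methyl-4-(prop-1-en-2-yl)-7-oxabicyclo[4.1.0]heptan-3-yl]propanoic acid | C=C(C)[C@@H]1C[C@H]2O[C@H]2C(=NN)[C@@]1(C)CCC(=O)O | intermediate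
11 | 3-[(1R,4R,6S)-4-hydroxy-1-methyl-6-(prop-1-en-2-yl)cyclohex-2-en-1-yl]propanoic acid | C=C(C)[C@@H]1C[C@@H](O)C=C[C@@]1(C)CCC(=O)O | intermediate
12 | 3-[(1R,6S)-1-methyl-4-oxo-6-(prop-1-en-2-yl)cyclohex-2-en-1-yl]propanoic acid | C=C(C)[C@@H]1CC(=O)C=C[C@@]1(C)CCC(=O)O | intermediate
13 | ethyl 2-acetyl-3-methylbutanoate (ethyl 2-isopropylacetoacetate) | CCOC(=O)C(C(C)C)C(C)=O | starting material
14 | ethyl 2-acetyl-2-bromo-3-methylbutanoate (racemic) | CCOC(=O)C(Br)(C(C)C)C(C)=O | intermediate
15 | ethyl 4-bromo-3-oxo-2-(propan-2-yl)butanoate (racemic) | CCOC(=O)C(C(C)C)C(=O)CBr | intermediate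
16 | 4-hydroxy-3-(propan-2-yl)furan-2(5H)-one | OC1=C(C(C)C)C(=O)OC1 | intermediate
17 | 4-methoxy-3-(propan-2-yl)furan-2(5H)-one | COC1=C(C(C)C)C(=O)OC1 | intermediate
18 | 4-methoxy-5-(phenylsulfonyl)-3-(propan-2-yl)furan-2(5H)-one (racemic) | COC1=C(C(C)C)C(=O)OC1S(=O)(=O)c1ccccc1 | intermediate
19 | 3-[(1S,2S)-5,8-dihydroxy-7-methoxy-1-methyl-4-oxo-6-(propan-2-yl)-2-(prop-1-en-2-yl)-1,2,3,4-tetrahydronaphthalen-1-yl]propanoic acid | C=C(C)[C@@H]1CC(=O)c2c(O)c(C(C)C)c(OC)c(O)c2[C@@]1(C)CCC(=O)O | target

**Step count and risks**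

Total: 10 steps. Longest linear sequence: 7 steps (steps 1–6, then 10); the donor branch is 3 steps (7–9).

Three steps most likely to fail:

1. Step 10. A hindered carbanion must add to a β-carbon next to a quaternary centre, and the tetronate carbonyl is a weaker electrophile than a phthalide. Fallback: set out from 18 and silylate it (t-BuMe2SiOTf, Et3N, CH2Cl2) to the silyloxyfuran tert-butyl{[4-methoxy-5-(phenylsulfonyl)-3-(propan-2-yl)furan-2-yl]oxy}dimethylsilane F4. A Lewis-acid-promoted vinylogous Mukaiyama–Michael addition of F4 to enone 12 (Me3SiOTf, CH2Cl2, −78 °C, the acid silylated in situ) then gives, after aqueous work-up, the Michael adduct 3-[(1S,6S)-2-[3-methoxy-5-oxo-2-(phenylsulfonyl)-4-(propan-2-yl)-2,5-dihydrofuran-2-yl]-1-methyl-4-oxo-6-(prop-1-en-2-yl)cyclohexyl]propanoic acid F5 (two new centres unassigned, both lost on aromatisation). LiOtBu in THF closes the ring by Dieckmann condensation and sulfinate loss, and the route is rejoined at 19.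

2. Step 1. The enantioselectivity of an alkenyl Grignard on an α-substituted enone is uncertain, and 1,2-addition may compete. Fallback: set out from 2 and transmetalate with ZnCl2 to isopropenylzinc chloride. This is added to cyclohex-2-en-1-one under [RhCl(binap)]2 catalysis (monovalent rhodium, BINAP enantiomer chosen for 3R) in the presence of Me3SiCl to give the silyl enol ether trimethyl{[(3R)-3-(prop-1-en-2-yl)cyclohex-1-en-1-yl]oxy}silane F1. MeLi then MeI methylate the regio-defined lithium enolate trans to the isopropenyl group, and the route is rejoined at 4.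

3. Step 5. Hydrazone formation at a ketone flanked by a quaternary carbon is slow, and Wharton yields are often moderate. Fallback: set out from 7 and O-triflate its dianion (KHMDS 2 equiv, PhNTf2, THF, −78 °C) to the vinyl triflate 3-[(1S,6S)-1-methyl-6-(prop-1-en-2-yl)-2-{[(trifluoromethyl)sulfonyl]oxy}cyclohex-2-en-1-yl]propanoic acid F2. Formate reduction (Pd(OAc)2, PPh3, HCO2H, Bu3N, DMF; zerovalent palladium formed in situ) gives the cyclohexene 3-[(1R,6S)-1-methyl-6-(prop-1-en-2-yl)cyclohex-2-en-1-yl]propanoic acid F3. Allylic oxidation of the only ring allylic CH2 (CrO3·3,5-dimethylpyrazole, CH2Cl2, −20 °C) then gives the enone, rejoining the route at 12; the isopropenyl allylic positions may compete in this oxidation.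

**Further compounds**
F1 | step 1 | trimethyl{[(3R)-3-(prop-1-en-2-yl)cyclohex-1-en-1-yl]oxy}silane | C=C(C)[C@@H]1CCCC(O[Si](C)(C)C)=C1
F2 | step 5 | 3-[(1S,6S)-1-methyl-6-(prop-1-en-2-yl)-2-{[(trifluoromethyl)sulfonyl]oxy}cyclohex-2-en-1-yl]propanoic acid | C=C(C)[C@@H]1CCC=C(OS(=O)(=O)C(F)(F)F)[C@@]1(C)CCC(=O)O
F3 | step 5 | 3-[(1R,6S)-1-methyl-6-(prop-1-en-2-yl)cyclohex-2-en-1-yl]propanoic acid | C=C(C)[C@@H]1CCC=C[C@@]1(C)CCC(=O)O
F4 | step 10 | tert-butyl{[4-methoxy-5-(phenylsulfonyl)-3-(propan-2-yl)furan-2-yl]oxy}dimethylsilane | COc1c(C(C)C)c(O[Si](C)(C)C(C)(C)C)oc1S(=O)(=O)c1ccccc1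
F5 | step 10 | 3-[(1S,6S)-2-[3-methoxy-5-oxo-2-(phenylsulfonyl)-4-(propan-2-yl)-2,5-dihydrofuran-2-yl]-1-methyl-4-oxo-6-(prop-1-en-2-yl)cyclohexyl]propanoic acid | C=C(C)[C@@H]1CC(=O)CC([C@@]1(C)CCC(=O)O)C1(OC(=O)C(C(C)C)=C1OC)S(=O)(=O)c1ccccc1
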